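**Retrosynthetic overview**
- The target is reached from a C2/C3 cis-diol precursor by orthoester-mediated isobutyrylation of the axial C3 oxygen, with acetonide removal in the same pot.
- Key disconnection C1–C7: a visible-light nickel cross-electrophile coupling joins a ring epoxy alcohol (fragment A) to a 2-iodoallyl isobutyrate (fragment B) and sets C1.
- Fragment A comes from toluene cis-dihydrodiol by two hydroxyl-directed epoxidations separated by anti hydrolysis of a vinyl epoxide; C5 and C6 are bought, and C2, C3, C4 follow from them.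
- Fragment B comes from (S)-malic acid acetonide (C10 bought): Grignard addition/lactonisation, alkenyllithium addition, and 1,3-anti hydroxyl-directed reduction, which sets C8.
- Ring order: the cyclohexane is bought intact; no carbocycle is built, only transient oxirane, dioxolane and orthoester rings.

Assumption: toluene cis-dihydrodiol (fermentation product) and the acetonide of natural (S)-malic acid are taken as purchasable chiral starting materials.

Locants used in names: ring C1 (bears the side chain), C2 (free OH), C3 (isobutyrate), C4 (methyl carbinol), C5 (acetate), C6 (isobutyrate); side chain C7 (=CH2), C8, C9, C10, C11; β is the ring face of the C1 side chain, α the opposite face.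

**Step 1**
Reactants: 1 (1S,2R)-3-methylcyclohexa-3,5-diene-1,2-diol
Product: 2 3β,4β-epoxy-4α-methylcyclohex-1-ene-5β,6β-diol
Conditions: VO(acac)2 (2 mol %), t-BuOOH (1.1 equiv, decane), CH2Cl2, 0 °C
Reagents that add atoms: tert-butyl hydroperoxide, CC(C)(C)OO
Why: Vanadium-catalysed hydroxyl-directed epoxidation, in which the allylic C5 hydroxyl delivers the peroxide to the β face of the more electron-rich trisubstituted C3=C4 alkene and so sets C3 and C4 syn to the bought diol.

**Step 2**
Reactants: 2 3β,4β-epoxy-4α-methylcyclohex-1-ene-5β,6β-diol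
Product: 4 5β-acetoxy-3β,4β-epoxy-4α-methylcyclohex-1-en-6β-yl 2-methylpropanoate, via 6-O-isobutyrate 3 (not isolated)
Conditions: (i-PrCO)2O (1.05 equiv), Et3N, DMAP (cat.), CH2Cl2, −40 °C; then Ac2O (2 equiv), 0 °C to rt
Reagents that add atoms: isobutyric anhydride, CC(C)C(=O)OC(=O)C(C)C; acetic anhydride, CC(=O)OC(C)=O
Why: Sterically differentiated DMAP-catalysed acylation, in which the C6 hydroxyl (next to a vinylic CH) is esterified before the C5 hydroxyl (next to the quaternary epoxide carbon), which is then acetylated in the same pot without touching a stereocentre.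

**Step 3**
Reactants: 4 5β-acetoxy-3β,4β-epoxy-4α-methylcyclohex-1-en-6β-yl 2-methylpropanoate
Product: 5 5β-acetoxy-3α,4β-dihydroxy-4α-methylcyclohex-1-en-6β-yl 2-methylpropanoate
Conditions: HClO4 (5 mol %), THF/H2O 4:1, 0 °C
Reagents that add atoms: water, O
Why: Acid-catalysed anti hydrolysis of a vinyl epoxide, in which water attacks the allylic C3 with inversion (the tertiary C4 is deactivated by the neighbouring acetoxy-bearing carbon), setting C3-OH α and leaving the C4 oxygen β.

**Step 4**
Reactants: 5 5β-acetoxy-3α,4β-dihydroxy-4α-methylcyclohex-1-en-6β-yl 2-methylpropanoate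
Product: 6 5β-acetoxy-1α,2α-epoxy-3α,4β-dihydroxy-4α-methylcyclohexan-6β-yl 2-methylpropanoate
Conditions: VO(acac)2 (5 mol %), t-BuOOH (1.5 equiv, decane), CH2Cl2, 0 °C to rt
Reagents that add atoms: tert-butyl hydroperoxide, CC(C)(C)OO
Why: Vanadium-catalysed directed epoxidation again, in which the allylic C3 hydroxyl on the α face delivers oxygen syn and so sets the 1α,2α-epoxide and thereby the later C2 configuration.

**Step 5**
Reactants: 7 (S)-2-(2,2-dimethyl-5-oxo-1,3-dioxolan-4-yl)acetic acid
Product: 9 (4S)-4-hydroxy-5,5-dimethyloxolan-2-one, via dihydroxy acid 8 (not isolated)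
Conditions: MeMgBr (5 equiv), THF, −20 °C to rt; then 2 M HCl, rt
Reagents that add atoms: methylmagnesium bromide, C[Mg]Br
Why: Double Grignard addition to the dioxolanone carbonyl (the magnesium carboxylate is inert) builds the C11 carbinol, and acidification closes the γ-lactone onto the tertiary hydroxyl while the bought malate stereocentre (C10) is carried through untouched.

**Step 6**
Reactants: 9 (4S)-4-hydroxy-5,5-dimethyloxolan-2-one; 10 (1-bromovinyl)trimethylsilane
Product: 12 (5S)-5,6-dihydroxy-6-methyl-2-(trimethylsilyl)hept-1-en-3-one, via 1-(trimethylsilyl)vinyllithium 11 (not isolated)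
Conditions: 10 (2.3 equiv), t-BuLi (4.6 equiv), Et2O, −78 °C; then 9, THF, −78 °C; AcOH quench
Reagents that add atoms: none
Why: Bromine–lithium exchange followed by alkenyllithium mono-addition to the γ-lactone, whose lithium hemiketal survives at −78 °C so that the ketone (in equilibrium with its lactol) is released only on quench and no stereocentre is formed.

**Step 7**
Reactants: 12 (5S)-5,6-dihydroxy-6-methyl-2-(trimethylsilyl)hept-1-en-3-one
Product: 13 (3S,5S)-6-methyl-2-(trimethylsilyl)hept-1-ene-3,5,6-triol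
Conditions: Me4NBH(OAc)3 (5 equiv), MeCN/AcOH 1:1, −30 °C
Reagents that add atoms: none
Why: Evans–Saksena reduction, in which the C10 hydroxyl exchanges onto boron and delivers hydride intramolecularly through a chair-like six-membered transition state, setting C8 1,3-anti to C10 (8S).

**Step 8**
Reactants: 13 (3S,5S)-6-methyl-2-(trimethylsilyl)hept-1-ene-3,5,6-triol
Product: 14 (2S)-1-[(4S)-2,2,5,5-tetramethyl-1,3-dioxolan-4-yl]-3-(trimethylsilyl)but-3-en-2-ol
Conditions: Me2C(OMe)2, pyridinium p-toluenesulfonate (cat.), CH2Cl2, rt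
Reagents that add atoms: 2,2-dimethoxypropane, COC(C)(C)OC
Why: Thermodynamic acetonide formation selects the vicinal C10/C11 diol (five-membered dioxolane) because the acetonide of the anti-1,3-diol would need a twist-boat, and no stereocentre changes.

**Step 9**
Reactants: 14 (2S)-1-[(4S)-2,2,5,5-tetramethyl-1,3-dioxolan-4-yl]-3-(trimethylsilyl)but-3-en-2-ol
Product: 15 (2S)-1-[(4S)-2,2,5,5-tetramethyl-1,3-dioxolan-4-yl]-3-(trimethylsilyl)but-3-en-2-yl 2-methylpropanoate
Conditions: (i-PrCO)2O, Et3N, DMAP (cat.), CH2Cl2, rt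
Reagents that add atoms: isobutyric anhydride, CC(C)C(=O)OC(=O)C(C)C
Why: DMAP-catalysed acylation of the only free hydroxyl installs the C8 isobutyrate with retention.

**Step 10**
Reactants: 15 (2S)-1-[(4S)-2,2,5,5-tetramethyl-1,3-dioxolan-4-yl]-3-(trimethylsilyl)but-3-en-2-yl 2-methylpropanoate
Product: 16 (2S)-3-iodo-1-[(4S)-2,2,5,5-tetramethyl-1,3-dioxolan-4-yl]but-3-en-2-yl 2-methylpropanoate
Conditions: N-iodosuccinimide (1.3 equiv), (CF3)2CHOH, 0 °C
Reagents that add atoms: N-iodosuccinimide, O=C1CCC(=O)N1I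
Why: Electrophilic ipso-iododesilylation of the vinylsilane in hexafluoroisopropanol gives the 1,1-disubstituted alkenyl iodide without touching C8 or C10.

**Step 11**
Reactants: 6 5β-acetoxy-1α,2α-epoxy-3α,4β-dihydroxy-4α-methylcyclohexan-6β-yl 2-methylpropanoate; 16 (2S)-3-iodo-1-[(4S)-2,2,5,5-tetramethyl-1,3-dioxolan-4-yl]but-3-en-2-yl 2-methylpropanoate
Product: 18 5β-acetoxy-2α,3α,4β-trihydroxy-4α-methyl-1β-{(3S)-3-(isobutyryloxy)-4-[(4S)-2,2,5,5-tetramethyl-1,3-dioxolan-4-yl]but-1-en-2-yl}cyclohexan-6β-yl 2-methylpropanoate, via trans-iodohydrin 17 (not isolated)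
Conditions: 16 (1.3 equiv), MgI2 (0.3 equiv), NiBr2·MeOCH2CH2OMe (10 mol %), 4,4'-di-tert-butyl-2,2'-bipyridine (12 mol %), 2,4,5,6-tetrakis(carbazol-9-yl)isophthalonitrile (2 mol %), Hantzsch ester (1.5 equiv), NaHCO3 (2 equiv), DMA, 450 nm LEDs, 20 °C
Reagents that add atoms: none
Why: Proposed new method: a hydroxyl-directed, iodide-relayed nickel/photoredox cross-electrophile coupling in which MgI2 chelates the C3 hydroxyl and the cis oxirane oxygen so that iodide opens the epoxide trans-diaxially at the distal C1 to give 17, monovalent nickel (or the photoreduced catalyst) abstracts the iodine to give a C1 radical, this radical is captured by the alkenylnickel formed from zerovalent nickel and 16, and reductive elimination from trivalent nickel forms C1–C7 on the β face (equatorial, trans to the magnesium-bound C2 oxygen and away from the axial α-C3 oxygen), which sets C1; the closest known reactions are the nickel/iodide co-catalysed reductive arylation of epoxides with metal reductants, the nickel/titanocene/photoredox arylation of epoxides and the MgI2-mediated distal opening of 2,3-epoxy alcohols, none of which has been shown with an alkenyl iodide under photoredox turnover or with hydroxyl direction on a fully oxygenated cyclohexene oxide.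

**Step 12**
Reactants: 18 5β-acetoxy-2α,3α,4β-trihydroxy-4α-methyl-1β-{(3S)-3-(isobutyryloxy)-4-[(4S)-2,2,5,5-tetramethyl-1,3-dioxolan-4-yl]but-1-en-2-yl}cyclohexan-6β-yl 2-methylpropanoate
Product: 21 CNP0348997.1 (target), via cyclic orthoester 19 (not isolated), via target acetonide 20 (not isolated)
Conditions: i-PrC(OMe)3 (3 equiv), p-TsOH·H2O (5 mol %), CH2Cl2, rt; then AcOH/H2O 4:1, rt to 40 °C
Reagents that add atoms: trimethyl orthoisobutyrate, COC(OC)(OC)C(C)C; water, O
Why: Orthoester exchange onto the only cis-diol (C2/C3) followed by kinetically controlled acid hydrolysis, which opens a cis-fused cyclic orthoester to the axial ester (C3) and the equatorial alcohol (C2) in the chair that keeps the side chain equatorial, while the same aqueous acid removes the acetonide and no stereocentre changes.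

**Compound list**
1 | (1S,2R)-3-methylcyclohexa-3,5-diene-1,2-diol (toluene cis-dihydrodiol; C5-OH and C6-OH β) | C1=CC=C(C)[C@@H](O)[C@H]1O | starting material
2 | 3β,4β-epoxy-4α-methylcyclohex-1-ene-5β,6β-diol | C1=C[C@H]2O[C@@]2(C)[C@@H](O)[C@H]1O | intermediate
3 | 3β,4β-epoxy-5β-hydroxy-4α-methylcyclohex-1-en-6β-yl 2-methylpropanoate | C1=C[C@H]2O[C@@]2(C)[C@@H](O)[C@H]1OC(=O)C(C)C | intermediate
4 | 5β-acetoxy-3β,4β-epoxy-4α-methylcyclohex-1-en-6β-yl 2-methylpropanoate | C1=C[C@H]2O[C@@]2(C)[C@@H](OC(C)=O)[C@H]1OC(=O)C(C)C | intermediate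
5 | 5β-acetoxy-3α,4β-dihydroxy-4α-methylcyclohex-1-en-6β-yl 2-methylpropanoate | C1=C[C@H](O)[C@@](C)(O)[C@@H](OC(C)=O)[C@H]1OC(=O)C(C)C | intermediate
6 | 5β-acetoxy-1α,2α-epoxy-3α,4β-dihydroxy-4α-methylcyclohexan-6β-yl 2-methylpropanoate (fragment A) | [C@@H]12O[C@@H]1[C@H](O)[C@@](C)(O)[C@@H](OC(C)=O)[C@H]2OC(=O)C(C)C | intermediate
7 | (S)-2-(2,2-dimethyl-5-oxo-1,3-dioxolan-4-yl)acetic acid | OC(=O)C[C@@H]1OC(C)(C)OC1=O | starting material
8 | (3S)-3,4-dihydroxy-4-methylpentanoic acid | OC(=O)C[C@H](O)C(C)(C)O | intermediate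
9 | (4S)-4-hydroxy-5,5-dimethyloxolan-2-one | O=C1C[C@H](O)C(C)(C)O1 | intermediate
10 | (1-bromovinyl)trimethylsilane | C=C(Br)[Si](C)(C)C | starting material
11 | 1-(trimethylsilyl)vinyllithium | [Li]C(=C)[Si](C)(C)C | intermediate
12 | (5S)-5,6-dihydroxy-6-methyl-2-(trimethylsilyl)hept-1-en-3-one (open form of the lactol) | C=C([Si](C)(C)C)C(=O)C[C@H](O)C(C)(C)O | intermediate
13 | (3S,5S)-6-methyl-2-(trimethylsilyl)hept-1-ene-3,5,6-triol | C=C([Si](C)(C)C)[C@@H](O)C[C@H](O)C(C)(C)O | intermediate
14 | (2S)-1-[(4S)-2,2,5,5-tetramethyl-1,3-dioxolan-4-yl]-3-(trimethylsilyl)but-3-en-2-ol | C=C([Si](C)(C)C)[C@@H](O)C[C@@H]1OC(C)(C)OC1(C)C | intermediate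
15 | (2S)-1-[(4S)-2,2,5,5-tetramethyl-1,3-dioxolan-4-yl]-3-(trimethylsilyl)but-3-en-2-yl 2-methylpropanoate | C=C([Si](C)(C)C)[C@H](C[C@@H]1OC(C)(C)OC1(C)C)OC(=O)C(C)C | intermediate
16 | (2S)-3-iodo-1-[(4S)-2,2,5,5-tetramethyl-1,3-dioxolan-4-yl]but-3-en-2-yl 2-methylpropanoate (fragment B) | C=C(I)[C@H](C[C@@H]1OC(C)(C)OC1(C)C)OC(=O)C(C)C | intermediate
17 | 5β-acetoxy-2α,3α,4β-trihydroxy-1β-iodo-4α-methylcyclohexan-6β-yl 2-methylpropanoate | I[C@H]1[C@H](O)[C@H](O)[C@@](C)(O)[C@@H](OC(C)=O)[C@H]1OC(=O)C(C)C | intermediate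
18 | 5β-acetoxy-2α,3α,4β-trihydroxy-4α-methyl-1β-{(3S)-3-(isobutyryloxy)-4-[(4S)-2,2,5,5-tetramethyl-1,3-dioxolan-4-yl]but-1-en-2-yl}cyclohexan-6β-yl 2-methylpropanoate | C=C([C@H]1[C@H](O)[C@H](O)[C@@](C)(O)[C@@H](OC(C)=O)[C@H]1OC(=O)C(C)C)[C@H](C[C@@H]2OC(C)(C)OC2(C)C)OC(=O)C(C)C | intermediate
19 | 2α,3α-O-(1-methoxy-2-methylpropylidene) cyclic orthoester of 18 (orthoester carbon unassigned) | C=C([C@H]1[C@@H]3OC(OC)(C(C)C)O[C@@H]3[C@@](C)(O)[C@@H](OC(C)=O)[C@H]1OC(=O)C(C)C)[C@H](C[C@@H]2OC(C)(C)OC2(C)C)OC(=O)C(C)C | intermediate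
20 | 10,11-O-isopropylidene derivative of the target (3α-isobutyrate of 18) | C=C([C@H]1[C@H](O)[C@H](OC(=O)C(C)C)[C@@](C)(O)[C@@H](OC(C)=O)[C@H]1OC(=O)C(C)C)[C@H](C[C@@H]2OC(C)(C)OC2(C)C)OC(=O)C(C)C | intermediate
21 | CNP0348997.1: 5β-acetoxy-2α,4β-dihydroxy-4α-methyl-1β-[(3S,5S)-5,6-dihydroxy-3-(isobutyryloxy)-6-methylhept-1-en-2-yl]cyclohexane-3α,6β-diyl bis(2-methylpropanoate) | C=C([C@H]1[C@H](O)[C@H](OC(=O)C(C)C)[C@@](C)(O)[C@@H](OC(C)=O)[C@H]1OC(=O)C(C)C)[C@H](C[C@H](O)C(C)(C)O)OC(=O)C(C)C | target

**Step count and risks**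
Total steps: 12. Longest linear sequence: 8 (steps 5 to 12, from 7); the ring branch is 6 (steps 1 to 4, 11, 12).

Three steps most likely to fail:

Step 11 (the proposed coupling). The site of oxirane opening, the capture of a hindered secondary radical flanked by two oxygenated carbons, and the face selectivity at C1 are all untested. The fallback uses known chemistry, run stepwise and thermally, and sets out from 6. MgBr2·OEt2 in Et2O/toluene at −20 °C opens the chelated 2,3-epoxy alcohol at the distal carbon to the isolable trans-bromohydrin 5β-acetoxy-1β-bromo-2α,3α,4β-trihydroxy-4α-methylcyclohexan-6β-yl 2-methylpropanoate F1. This secondary bromide and 16 are then joined by the established nickel-catalysed reductive alkyl–alkenyl cross-electrophile coupling with a metal reductant (NiI2, 4,4'-di-tert-butyl-2,2'-bipyridine, NaI, Mn powder, DMA, 25 °C). The fallback comes back to the route at 18.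

Step 12. The orthoester may open to the equatorial C2 ester, or the C3 ester may migrate to C2 during the acetonide hydrolysis. The fallback sets out from 6 and differentiates the two oxygens before the coupling instead of after it. Isobutyric anhydride/DMAP acylates the secondary C3 hydroxyl (the tertiary C4 hydroxyl is inert) to give the epoxy triester 5β-acetoxy-1α,2α-epoxy-4β-hydroxy-4α-methylcyclohexane-3α,6β-diyl bis(2-methylpropanoate) F2. Under the step 11 conditions iodide opens F2 at C1 by trans-diaxial (Fürst–Plattner) control without chelation, via 5β-acetoxy-2α,4β-dihydroxy-1β-iodo-4α-methylcyclohexane-3α,6β-diyl bis(2-methylpropanoate) F3, and coupling with 16 gives 20 directly. The fallback comes back to the route at 20, which AcOH/H2O converts to 21.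

Step 1. The free dienediol may aromatise, or the C6 hydroxyl may direct epoxidation to the C1=C2 alkene. The fallback sets out from 1 and reverses the order. Isobutyric anhydride/pyridine at −40 °C acylates the less hindered C6 hydroxyl to (1S,6R)-6-hydroxy-5-methylcyclohexa-2,4-dien-1-yl 2-methylpropanoate F4. VO(acac)2/t-BuOOH then has only the allylic C5 hydroxyl to direct it and epoxidises C3=C4 on the β face. The fallback comes back to the route at 3, which is acetylated to 4 as in step 2.

**Further compounds**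
F1 | step 11 | 5β-acetoxy-1β-bromo-2α,3α,4β-trihydroxy-4α-methylcyclohexan-6β-yl 2-methylpropanoate | Br[C@H]1[C@H](O)[C@H](O)[C@@](C)(O)[C@@H](OC(C)=O)[C@H]1OC(=O)C(C)C
F2 | step 12 | 5β-acetoxy-1α,2α-epoxy-4β-hydroxy-4α-methylcyclohexane-3α,6β-diyl bis(2-methylpropanoate) | [C@@H]12O[C@@H]1[C@H](OC(=O)C(C)C)[C@@](C)(O)[C@@H](OC(C)=O)[C@H]2OC(=O)C(C)C
F3 | step 12 | 5β-acetoxy-2α,4β-dihydroxy-1β-iodo-4α-methylcyclohexane-3α,6β-diyl bis(2-methylpropanoate) | I[C@H]1[C@H](O)[C@H](OC(=O)C(C)C)[C@@](C)(O)[C@@H](OC(C)=O)[C@H]1OC(=O)C(C)C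
F4 | step 1 | (1S,6R)-6-hydroxy-5-methylcyclohexa-2,4-dien-1-yl 2-methylpropanoate | C1=CC=C(C)[C@@H](O)[C@H]1OC(=O)C(C)C
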